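Borregomycin E consists of two 6-chloroindoles fused head-to-head to a central benzene, ring C (C4b, C5, C6, C6a, C11a, C11b), which carries both methoxy groups. Ring C is cut into the four-carbon diene C11b=C4b–C5=C6, that is the C2=C3 bond of one indole extended by an oxygenated ketene acetal, and the C6a=C11a (C3=C2) bond of a 3-nitroindole. One cycloaddition forms C11a–C11b and C6–C6a, closes ring C and, by loss of HNO2 and methanol, aromatises it with both oxygens in place. The precursors are an N-Boc 6-chloroindol-3-yl ketene methyl trimethylsilyl acetal bearing the C5 methoxy group and 6-chloro-3-nitro-1-(phenylsulfonyl)indole.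

Key step: step 8

Numbering: indolo[2,3-a]carbazole numbering is used throughout. N12, C11b, C4b, C5 and C6 come from the diene half. N11, C11a and C6a come from the nitroindole half.

Assumption: the mixed methyl silyl ketal formed at C6 is taken to aromatise by loss of methanol, as vinylketene methyl silyl acetals normally do. C6 therefore emerges as a silyl ether or phenol and one O-methylation is budgeted; any fully methylated material formed directly by loss of silanol passes through that methylation unchanged.

Step 1
Reactants: 1 6-chloroindole; 2 oxalyl chloride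
Product: 4 methyl 2-(6-chloro-1H-indol-3-yl)-2-oxoacetate, via 6-chloroindol-3-ylglyoxylyl chloride 3 (not isolated)
Conditions: (COCl)2, Et2O, 0 °C to rt; then MeOH, 0 °C to rt
Reagents that add atoms: methanol (SMILES CO)
Why: Free indoles undergo uncatalysed Friedel–Crafts acylation at C3 with oxalyl chloride and the acid chloride is then esterified by methanol, a standard sequence that brings in C5 and C6 and stops at one indole per two-carbon unit because the acyl product is deactivated, whereas acid-promoted alkylation with a glyoxylate acetal would risk ionisation of the product and capture of a second indole.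

Step 2
Reactants: 4 methyl 2-(6-chloro-1H-indol-3-yl)-2-oxoacetate
Product: 5 tert-butyl 6-chloro-3-(2-methoxy-2-oxoacetyl)indole-1-carboxylate
Conditions: Boc2O, DMAP (cat.), CH2Cl2, rt
Reagents that add atoms: di-tert-butyl dicarbonate (SMILES CC(C)(C)OC(=O)OC(=O)OC(C)(C)C)
Why: DMAP-catalysed N-acylation of the acidic 3-acylindole N–H with Boc2O is routine and installs the electron-withdrawing group that later damps the enamine character of N12.

Step 3
Reactants: 5 tert-butyl 6-chloro-3-(2-methoxy-2-oxoacetyl)indole-1-carboxylate
Product: 6 tert-butyl 6-chloro-3-(1-hydroxy-2-methoxy-2-oxoethyl)indole-1-carboxylate (racemic)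
Conditions: NaBH4 (0.5 equiv), THF/MeOH, −20 to 0 °C; aq. NH4Cl
Reagents that add atoms: none
Why: Chemoselective borohydride reduction: with N1 acylated the ketone is no longer a vinylogous amide and, activated by the neighbouring ester, it is reduced at low temperature well before the ester, the new carbinol stereocentre being formed as a racemate on purpose because it is erased in step 5.

Step 4
Reactants: 6 tert-butyl 6-chloro-3-(1-hydroxy-2-methoxy-2-oxoethyl)indole-1-carboxylate
Product: 7 tert-butyl 6-chloro-3-(1,2-dimethoxy-2-oxoethyl)indole-1-carboxylate (racemic)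
Conditions: MeI (excess), Ag2O, 4 Å molecular sieves, MeCN, 40 °C, dark
Reagents that add atoms: iodomethane (SMILES CI)
Why: Purdie methylation (Ag2O/MeI) etherifies α-hydroxy esters of the mandelate type under essentially neutral conditions, so enolisation, C-methylation and intermolecular Boc transfer, all possible with a strong base, are avoided.

Step 5
Reactants: 7 tert-butyl 6-chloro-3-(1,2-dimethoxy-2-oxoethyl)indole-1-carboxylate
Product: 9 tert-butyl 6-chloro-3-[(Z)-1,2-dimethoxy-2-(trimethylsilyloxy)ethenyl]indole-1-carboxylate, via lithium ester enolate 8 (not isolated)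
Conditions: LiN(SiMe3)2, THF, −78 °C; Me3SiCl, −78 °C to rt; concentrate, take up in pentane, filter under argon; used crude
Reagents that add atoms: chlorotrimethylsilane (SMILES C[Si](C)(C)Cl)
Why: The α-proton, flanked by ester, methoxy and indolyl groups, is far more acidic than indole C2–H, so the amide base gives the lithium-chelated enolate 8, which is silylated on oxygen (silyl ketene acetal formation as used for Ireland–Claisen substrates); the stereocentre of 7 disappears and the alkene geometry (Z expected from the chelate) has no lasting consequence because C6 becomes trigonal again in step 8.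

Step 6
Reactants: 1 6-chloroindole; 10 benzenesulfonyl chloride
Product: 11 6-chloro-1-(phenylsulfonyl)indole
Conditions: 50% aq. NaOH, Bu4NHSO4 (cat.), toluene, rt
Reagents that add atoms: none
Why: Phase-transfer N-sulfonylation of the indolyl anion is a standard protection and provides the acceptor group that the dienophile needs on nitrogen.

Step 7
Reactants: 11 6-chloro-1-(phenylsulfonyl)indole
Product: 12 6-chloro-3-nitro-1-(phenylsulfonyl)indole
Conditions: fuming HNO3, Ac2O, −70 °C to rt
Reagents that add atoms: nitric acid (SMILES O[N+](=O)[O-]), acting as acetyl nitrate (SMILES CC(=O)O[N+](=O)[O-])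
Why: Electrophilic aromatic nitration with acetyl nitrate made at low temperature is the established way to 3-nitro-1-(phenylsulfonyl)indoles, C3 remaining the most reactive position of the N-sulfonylindole and the chlorine further deactivating the benzo ring.

Step 8
Reactants: 9 tert-butyl 6-chloro-3-[(Z)-1,2-dimethoxy-2-(trimethylsilyloxy)ethenyl]indole-1-carboxylate; 12 6-chloro-3-nitro-1-(phenylsulfonyl)indole
Product: 16 tert-butyl 2,9-dichloro-6-hydroxy-5-methoxy-11-(phenylsulfonyl)indolo[2,3-a]carbazole-12-carboxylate, via nitro cycloadduct 13 (not isolated), via dihydro ketal 14 (not isolated), via aryl trimethylsilyl ether 15 (not isolated)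
Conditions: 9 (2 equiv), 2,6-di-tert-butyl-4-methylpyridine, PhMe, sealed tube, 110 °C; then 1 M HCl, THF, 0 °C
Reagents that add atoms: none
Why: The two oxygens on C6 push electron density through C5=C6 and C4b=C11b so that C11b is the nucleophilic terminus of the diene (vinylogous ketene acetal), while the nitro group makes C2 of 12 (future C11a) the electrophilic end of a nitroalkene-like C2=C3 bond; a normal-electron-demand Diels–Alder reaction, concerted but strongly asynchronous or, at the limit, a vinylogous Mukaiyama–Michael addition followed by attack of the nitronate carbon C6a on the silyloxycarbenium carbon C6, therefore forms C11a–C11b and C6–C6a. Ring C is closed in the (4+2) mode (6-(enolexo)-exo-trig for the second bond in the stepwise limit). The closest known reaction types are the thermal cycloadditions of N-sulfonyl-3-nitroindoles with 1-alkoxy-3-silyloxybutadienes and related oxygenated dienes, which end in carbazoles after extrusion of nitrous acid, and the Diels–Alder reactions of N-acyl-3-vinylindoles through C2=C3 and the vinyl group; the present pairing of the two partners is a new substrate combination. Adduct 13 has four transient stereocentres (C6, C6a, C11a, C11b; the C6a/C11a fusion is cis because the addition is suprafacial) and none survives: HNO2 leaves across C6a–C11a to restore the indole in 14, the mixed methyl silyl ketal at C6 ionises with loss of its more basic methoxy group, C11b–H is lost to give the benzenoid silyl ether 15, and the acidic work-up frees phenol 16. The selectivities needed are head-to-head regiochemistry and bonding through C11b instead of C5: N-Boc weakens the opposing enamine donation of N12, C6 with its two oxygens is not a nucleophilic site, C5 is fully substituted, and the Z geometry of 9 puts the small methoxy group on the inside of the s-cis diene. The hindered pyridine traps HNO2 so that the acid-labile diene, used in excess, survives the heating.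

Step 9
Reactants: 16 tert-butyl 2,9-dichloro-6-hydroxy-5-methoxy-11-(phenylsulfonyl)indolo[2,3-a]carbazole-12-carboxylate
Product: 17 tert-butyl 2,9-dichloro-5,6-dimethoxy-11-(phenylsulfonyl)indolo[2,3-a]carbazole-12-carboxylate
Conditions: MeI, K2CO3, DMF, rt, argon
Reagents that add atoms: iodomethane (SMILES CI)
Why: Williamson ether synthesis on the only acidic site, the C6 phenol, with both nitrogens still blocked so that N-methylation cannot occur and carbonate in an aprotic solvent leaving carbamate, sulfonamide and aryl chlorides alone.

Step 10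
Reactants: 17 tert-butyl 2,9-dichloro-5,6-dimethoxy-11-(phenylsulfonyl)indolo[2,3-a]carbazole-12-carboxylate
Product: 19 borregomycin E (2,9-dichloro-5,6-dimethoxy-11,12-dihydroindolo[2,3-a]carbazole), via N12-H sulfonamide 18 (not isolated)
Conditions: KOH (excess), THF/MeOH/H2O (degassed), 60 °C, argon; then aq. NH4Cl
Reagents that add atoms: none
Why: Both N-substituents sit on weakly basic indole-type nitrogens that are good leaving groups, so hydroxide cleaves the carbamate and then the sulfonamide by nucleophilic acyl and sulfonyl substitution, helped by relief of the crowding between the two groups in the N11/N12 bay, and, unlike a dissolving-metal desulfonylation, it leaves the two aryl chlorides untouched.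

Compound list
1 | 6-chloroindole | Clc1ccc2cc[nH]c2c1 | starting material
2 | oxalyl chloride | O=C(Cl)C(=O)Cl | starting material
3 | 2-(6-chloro-1H-indol-3-yl)-2-oxoacetyl chloride | O=C(Cl)C(=O)c1c[nH]c2cc(Cl)ccc12 | intermediate (not isolated)
4 | methyl 2-(6-chloro-1H-indol-3-yl)-2-oxoacetate | COC(=O)C(=O)c1c[nH]c2cc(Cl)ccc12 | intermediate
5 | tert-butyl 6-chloro-3-(2-methoxy-2-oxoacetyl)indole-1-carboxylate | COC(=O)C(=O)c1cn(C(=O)OC(C)(C)C)c2cc(Cl)ccc12 | intermediate
6 | tert-butyl 6-chloro-3-(1-hydroxy-2-methoxy-2-oxoethyl)indole-1-carboxylate, racemic | COC(=O)C(O)c1cn(C(=O)OC(C)(C)C)c2cc(Cl)ccc12 | intermediate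
7 | tert-butyl 6-chloro-3-(1,2-dimethoxy-2-oxoethyl)indole-1-carboxylate, racemic | COC(=O)C(OC)c1cn(C(=O)OC(C)(C)C)c2cc(Cl)ccc12 | intermediate
8 | lithium enolate of 7, chelated geometry with O–Li cis to the C5 methoxy group | [Li+].[O-]/C(OC)=C(\OC)c1cn(C(=O)OC(C)(C)C)c2cc(Cl)ccc12 | intermediate (not isolated)
9 | tert-butyl 6-chloro-3-[(Z)-1,2-dimethoxy-2-(trimethylsilyloxy)ethenyl]indole-1-carboxylate (Z isomer drawn; the E isomer would serve equally) | C[Si](C)(C)O/C(OC)=C(\OC)c1cn(C(=O)OC(C)(C)C)c2cc(Cl)ccc12 | intermediate (key-step precursor)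
10 | benzenesulfonyl chloride | O=S(=O)(Cl)c1ccccc1 | starting material
11 | 6-chloro-1-(phenylsulfonyl)indole | O=S(=O)(c1ccccc1)n1ccc2ccc(Cl)cc21 | intermediate
12 | 6-chloro-3-nitro-1-(phenylsulfonyl)indole | O=[N+]([O-])c1cn(S(=O)(=O)c2ccccc2)c2cc(Cl)ccc12 | intermediate (key-step precursor)
13 | primary cycloadduct, tert-butyl 2,9-dichloro-5,6-dimethoxy-6a-nitro-11-(phenylsulfonyl)-6-(trimethylsilyloxy)-6,6a,11a,11b-tetrahydroindolo[2,3-a]carbazole-12-carboxylate, racemic, cis C6a/C11a fusion, C6 and C11b unassigned | COC1=C2c3ccc(Cl)cc3N(C(=O)OC(C)(C)C)C2[C@H]2N(S(=O)(=O)c3ccccc3)c3cc(Cl)ccc3[C@@]2([N+](=O)[O-])C1(OC)O[Si](C)(C)C | intermediate (not isolated)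
14 | tert-butyl 2,9-dichloro-5,6-dimethoxy-11-(phenylsulfonyl)-6-(trimethylsilyloxy)-6,11b-dihydroindolo[2,3-a]carbazole-12-carboxylate, diastereomer mixture | COC1=C2c3ccc(Cl)cc3N(C(=O)OC(C)(C)C)C2c2n(S(=O)(=O)c3ccccc3)c3cc(Cl)ccc3c2C1(OC)O[Si](C)(C)C | intermediate (not isolated)
15 | tert-butyl 2,9-dichloro-5-methoxy-11-(phenylsulfonyl)-6-(trimethylsilyloxy)indolo[2,3-a]carbazole-12-carboxylate | COc1c(O[Si](C)(C)C)c2c3ccc(Cl)cc3n(S(=O)(=O)c3ccccc3)c2c2n(C(=O)OC(C)(C)C)c3cc(Cl)ccc3c12 | intermediate (not isolated)
16 | tert-butyl 2,9-dichloro-6-hydroxy-5-methoxy-11-(phenylsulfonyl)indolo[2,3-a]carbazole-12-carboxylate | COc1c(O)c2c3ccc(Cl)cc3n(S(=O)(=O)c3ccccc3)c2c2n(C(=O)OC(C)(C)C)c3cc(Cl)ccc3c12 | intermediate (key-step product)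
17 | tert-butyl 2,9-dichloro-5,6-dimethoxy-11-(phenylsulfonyl)indolo[2,3-a]carbazole-12-carboxylate | COc1c(OC)c2c3ccc(Cl)cc3n(S(=O)(=O)c3ccccc3)c2c2n(C(=O)OC(C)(C)C)c3cc(Cl)ccc3c12 | intermediate
18 | 2,9-dichloro-5,6-dimethoxy-11-(phenylsulfonyl)-11,12-dihydroindolo[2,3-a]carbazole | COc1c(OC)c2c3ccc(Cl)cc3n(S(=O)(=O)c3ccccc3)c2c2[nH]c3cc(Cl)ccc3c12 | intermediate (not isolated)
19 | borregomycin E, 2,9-dichloro-5,6-dimethoxy-11,12-dihydroindolo[2,3-a]carbazole | COc1c(OC)c2c3ccc(Cl)cc3[nH]c2c2[nH]c3cc(Cl)ccc3c12 | target

Total step count: 10. Longest linear sequence: 8 (steps 1–5, 8, 9, 10).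

Steps most likely to fail

1. Step 8.
- The ketene acetal may bond through C5 in a simple Mukaiyama–Michael addition.
- Silyl transfer to the nitronate may interrupt the second bond formation.
- The two N-substituents may hinder the head-to-head approach and strain the N11/N12 bay on aromatisation. Premature loss of the Boc group for this reason would be harmless, because the phenol stays far more acidic than an indole-type N–H in step 9 and everything converges in step 10.
- The diene may be destroyed by the acid set free.

The fallback sets out from 11 and rejoins the route at the target 19. It builds C11a–C11b first and uses the twofold symmetry of the target. C2-lithiation of 11 (LiN(iPr)2, THF, −78 °C) and oxidative homocoupling with CuCl2 should give 6,6'-dichloro-1,1'-bis(phenylsulfonyl)-2,2'-biindole F1. KOH in MeOH/THF at reflux removes both sulfonyl groups to give 6,6'-dichloro-1H,1'H-2,2'-biindole F2. Double Friedel–Crafts acylation at C3 and C3' with oxalyl chloride 2 (1,2-dichloroethane, 0 °C to reflux) closes ring C as 2,9-dichloro-11,12-dihydroindolo[2,3-a]carbazole-5,6-dione F3. Na2S2O4 in THF/H2O reduces the quinone to 2,9-dichloro-11,12-dihydroindolo[2,3-a]carbazole-5,6-diol F4. This is O-methylated without isolation (MeI, K2CO3, DMF, argon) to give 19, the much less acidic N–H groups staying untouched.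

2. Step 5. The trimethylsilyl ketene acetal may hydrolyse, or its silyl group may migrate from oxygen to carbon, during the non-aqueous isolation and the later heating. It cannot be purified.

The fallback sets out from 7 and rejoins at 16, with a robust silyl group and a separate fluoride step. The same enolate is trapped with tBuMe2SiCl in THF/DMPU to give tert-butyl 3-[(Z)-2-(tert-butyldimethylsilyloxy)-1,2-dimethoxyethenyl]-6-chloroindole-1-carboxylate F5, which tolerates aqueous work-up and rapid filtration through Et3N-deactivated silica. Cycloaddition with 12 as in step 8, without the acidic work-up, should stop at the isolable tert-butyl 6-(tert-butyldimethylsilyloxy)-2,9-dichloro-5-methoxy-11-(phenylsulfonyl)indolo[2,3-a]carbazole-12-carboxylate F6. Bu4NF buffered with AcOH (THF, 0 °C) then releases 16.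

3. Step 10. Sulfonamide cleavage may be incomplete, nitrogen may be alkylated by the sulfonate ester formed through methoxide attack at sulfur, or the electron-rich product may be air-oxidised in hot base.

The fallback sets out from 17 and rejoins at 19 by two orthogonal, non-hydrolytic operations. TFA in CH2Cl2 at rt removes the Boc group to give 18, isolated this time. Bu4NF in THF at reflux then cleaves the N-sulfonyl group by attack of fluoride at sulfur. No compound outside the list is made (F0).

Further compounds
F1 | step 8 | 6,6'-dichloro-1,1'-bis(phenylsulfonyl)-2,2'-biindole | O=S(=O)(c1ccccc1)n1c(-c2cc3ccc(Cl)cc3n2S(=O)(=O)c2ccccc2)cc2ccc(Cl)cc21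
F2 | step 8 | 6,6'-dichloro-1H,1'H-2,2'-biindole | Clc1ccc2cc(-c3cc4ccc(Cl)cc4[nH]3)[nH]c2c1
F3 | step 8 | 2,9-dichloro-11,12-dihydroindolo[2,3-a]carbazole-5,6-dione | O=C1C(=O)c2c([nH]c3cc(Cl)ccc23)-c2[nH]c3cc(Cl)ccc3c21
F4 | step 8 | 2,9-dichloro-11,12-dihydroindolo[2,3-a]carbazole-5,6-diol | Oc1c(O)c2c3ccc(Cl)cc3[nH]c2c2[nH]c3cc(Cl)ccc3c12
F5 | step 5 | tert-butyl 3-[(Z)-2-(tert-butyldimethylsilyloxy)-1,2-dimethoxyethenyl]-6-chloroindole-1-carboxylate | CC(C)(C)[Si](C)(C)O/C(OC)=C(\OC)c1cn(C(=O)OC(C)(C)C)c2cc(Cl)ccc12
F6 | step 5 | tert-butyl 6-(tert-butyldimethylsilyloxy)-2,9-dichloro-5-methoxy-11-(phenylsulfonyl)indolo[2,3-a]carbazole-12-carboxylate | COc1c(O[Si](C)(C)C(C)(C)C)c2c3ccc(Cl)cc3n(S(=O)(=O)c3ccccc3)c2c2n(C(=O)OC(C)(C)C)c3cc(Cl)ccc3c12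
F0 | step 10 | none | none
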